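Hardest: placing farnesyl at C6 and not C8 (a 3'-farnesyl-2',4',6'-trihydroxychalcone can close through either ortho oxygen), and keeping C2, which is lost whenever ring C opens to that chalcone. The route therefore never contains a chalcone.
Enabling feature: ring A (C4a–C8a) and ring B (C1'–C6') are both resorcinols substituted at the carbon meta to both oxygens (C8a–O1 and C1'–C2). O1 is para to C6, and C2 is the β-carbon of the C4 carbonyl, so ring C can exist first as a flat, configurationally inert chromone.
Cuts, in retrosynthetic order: C2–C1'; then O1–C2, C3–C4 and C4–C4a (ring C from ethyne and formaldehyde); then C8a–O1; then C6–C1''.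
Forward, ring A/C: one resorcinol bis-MOM ether serves both rings. Farnesyl enters between its two ethers, and O1 is then put para to it by sterically ruled C–H borylation/oxidation. This makes C4a and C8 equivalent, so formylation, ethynylation and oxidation/6-endo closure can give only the 6-farnesyl chromone.
Forward, ring B and union: the same C–H borylation on the unsubstituted ether gives the ring B boronic acid, which is joined to C2 of the chromone by dearomatising Rh/chiral-diene 1,4-addition. Four MOM groups are then removed in one operation.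
Stereochemistry: C2 (S) comes from the catalyst in that addition. The two E double bonds are bought with farnesyl bromide and never touched.

Key step: step 9

Assumption: the sense of induction of the Rh/(S,S)-diene catalyst (aryl to the C2 Re face, giving S) is taken from its behaviour with 2-cyclohexenone, to which the chromone maps atom for atom. The enantiomeric diene is equally available if the opposite sense is found.
Abbreviations: farnesyl = (2E,6E)-3,7,11-trimethyldodeca-2,6,10-trien-1-yl; MOM = CH2OCH3. Flavanone numbering is used for target atoms throughout.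

Step 1
Reactants: 1 resorcinol
Product: 2 1,3-bis(methoxymethoxy)benzene
Conditions: NaH (2.4 equiv), MOMCl (2.4 equiv), DMF, 0 °C to rt
Reagents that add atoms: chloromethyl methyl ether (MOMCl), COCCl
Why: Williamson-type O-alkylation of the bis-phenoxide gives the bis-acetal, which later serves both as protecting group and as ortho-directing group.

Step 2
Reactants: 2 1,3-bis(methoxymethoxy)benzene; 3 (2E,6E)-farnesyl bromide
Product: 5 2-[(2E,6E)-farnesyl]-1,3-bis(methoxymethoxy)benzene, via aryllithium 4 (not isolated)
Conditions: n-BuLi (1.1 equiv), THF, 0 °C to rt; then 3, −78 °C to rt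
Reagents that add atoms: n-butyllithium, [Li]CCCC (supplies only the lithium of 4)
Why: Directed ortho-metalation takes place at the carbon between the two chelating MOM ethers, and SN2 alkylation of 4 at the primary allylic carbon of 3 forms C6–C1'' without touching either E double bond, as is well known for 2-prenylated resorcinol ethers.

Step 3
Reactants: 5 2-[(2E,6E)-farnesyl]-1,3-bis(methoxymethoxy)benzene
Product: 7 4-[(2E,6E)-farnesyl]-3,5-bis(methoxymethoxy)phenol, via boronate 6 (not isolated)
Conditions: [Ir(OMe)(cod)]2 (1.5 mol %), dtbpy (3 mol %), B2pin2 (1.0 equiv), MTBE, 40 °C; evaporate; NaBO3·4H2O (3 equiv), THF/H2O, rt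
Reagents that add atoms: bis(pinacolato)diboron, CC1(C)OB(OC1(C)C)B1OC(C)(C)C(C)(C)O1 (boryl group of 6); sodium perborate, [Na+].[O-]OB=O (the oxygen atom, future O1)
Why: Iridium-catalysed aromatic C–H borylation is ruled by sterics and should strike only the one ring C–H of 5 that has no ortho substituent (para to farnesyl, meta to both ethers), the trisubstituted alkenes being poor partners for the Ir–boryl catalyst, and ipso-oxidation of 6 by perborate then places the future O1 there and leaves two equivalent ring C–H positions (future C4a and C8).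

Step 4
Reactants: 7 4-[(2E,6E)-farnesyl]-3,5-bis(methoxymethoxy)phenol
Product: 9 3-[(2E,6E)-farnesyl]-6-hydroxy-2,4-bis(methoxymethoxy)benzaldehyde, via salicyl alcohol 8 (not isolated)
Conditions: MgCl2 (2 equiv), Et3N (4 equiv), (CH2O)n (7 equiv), MeCN, 80 °C; citrate buffer (pH 4–5) work-up
Reagents that add atoms: formaldehyde (from paraformaldehyde), C=O
Why: In the Casnati–Skattebøl ortho-formylation the magnesium phenoxide delivers formaldehyde to an ortho carbon and 8 is oxidised by hydride transfer to a second formaldehyde, and because the para position is blocked and both ortho positions are equivalent only one aldehyde can form, under basic conditions that spare MOM ethers and alkenes.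

Step 5
Reactants: 9 3-[(2E,6E)-farnesyl]-6-hydroxy-2,4-bis(methoxymethoxy)benzaldehyde
Product: 10 racemic 1-{3-[(2E,6E)-farnesyl]-6-hydroxy-2,4-bis(methoxymethoxy)phenyl}prop-2-yn-1-ol
Conditions: HC≡CMgBr (3 equiv), THF, 0 °C to rt; sat. aq NH4Cl at 0 °C; used crude
Reagents that add atoms: ethynylmagnesium bromide, C#C[Mg]Br
Why: Grignard 1,2-addition to the aldehyde, after the first equivalent has deprotonated the phenol, brings in C3 and C2, and the new carbinol centre is racemic and is erased in step 6.

Step 6
Reactants: 10 racemic 1-{3-[(2E,6E)-farnesyl]-6-hydroxy-2,4-bis(methoxymethoxy)phenyl}prop-2-yn-1-ol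
Product: 12 6-[(2E,6E)-farnesyl]-5,7-bis(methoxymethoxy)-4H-chromen-4-one, via ynone 11 (not isolated)
Conditions: MnO2 (15 equiv), CH2Cl2, rt; filter; DMAP (10 mol %), CH2Cl2, rt
Reagents that add atoms: none
Why: Manganese dioxide oxidises the doubly activated (benzylic and propargylic) carbinol, the phenol being a poor substrate because both MOM ethers are meta to it, and nucleophile-catalysed 6-endo-dig oxa-Michael addition of the only free hydroxyl (O1–H) to the terminal alkynone carbon closes ring C, so that only the 6-farnesyl chromone can arise.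

Step 7
Reactants: 2 1,3-bis(methoxymethoxy)benzene
Product: 13 2-[3,5-bis(methoxymethoxy)phenyl]-4,4,5,5-tetramethyl-1,3,2-dioxaborolane
Conditions: [Ir(OMe)(cod)]2 (1 mol %), dtbpy (2 mol %), B2pin2 (1.0 equiv), THF, 60 °C
Reagents that add atoms: bis(pinacolato)diboron, CC1(C)OB(OC1(C)C)B1OC(C)(C)C(C)(C)O1
Why: The same sterically ruled iridium-catalysed C–H borylation strikes the only C–H of 2 that is not ortho to a MOM ether and so marks the future C1', a carbon that electrophilic substitution of a resorcinol cannot reach.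

Step 8
Reactants: 13 2-[3,5-bis(methoxymethoxy)phenyl]-4,4,5,5-tetramethyl-1,3,2-dioxaborolane
Product: 14 [3,5-bis(methoxymethoxy)phenyl]boronic acid
Conditions: NaIO4 (3 equiv), NH4OAc (3 equiv), acetone/H2O, rt
Reagents that add atoms: water, O
Why: Periodate glycol cleavage of the liberated pinacol drives hydrolysis of the pinacol ester in a buffered medium that MOM ethers tolerate, and the free boronic acid transmetallates to rhodium under much milder conditions than the ester.

Step 9
Reactants: 12 6-[(2E,6E)-farnesyl]-5,7-bis(methoxymethoxy)-4H-chromen-4-one; 14 [3,5-bis(methoxymethoxy)phenyl]boronic acid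
Product: 15 (2S)-6-[(2E,6E)-farnesyl]-5,7-bis(methoxymethoxy)-2-[3,5-bis(methoxymethoxy)phenyl]chroman-4-one
Conditions: [RhCl(C2H4)2]2 (2.5 mol %), (1S,4S)-2,5-diphenylbicyclo[2.2.2]octa-2,5-diene (5.5 mol %), aq KOH (10 mol %), 14 (2 equiv), toluene/H2O 10:1, 30–50 °C
Reagents that add atoms: none
Why: Transmetallation of 14 to the hydroxorhodium(I)–diene complex gives an aryl–rhodium species that binds C2=C3 of 12 and inserts it with C–C bond formation at C2, and water protonates the resulting oxa-π-allyl rhodium enolate at C3, which returns Rh–OH and releases boric acid. The closest known reaction type is the Hayashi–Miyaura asymmetric 1,4-addition of arylboronic acids to 4H-chromen-4-ones, 5,7-dioxygenated ones included. No ring is closed: the step saturates C2–C3 of the preformed flat pyranone ring C (a dearomatisation of the γ-pyrone) and at the same stroke joins ring B to the A/C bicycle, so the complete carbon skeleton and the only stereocentre appear together. C2 is controlled by the C2-symmetric diene, whose phenyl groups leave open only the arrangement in which the bound enone offers its C2 Re face to the migrating aryl group, which gives (S). The step needs chemoselectivity for the enone over the three trisubstituted alkenes, which neither chelate rhodium nor insert into aryl–Rh, and 1,4- over 1,2-addition, which the peri 5-OMOM group and the O7 donor secure by shielding and deactivating C4. It also needs the configuration to hold after addition, which the nearly neutral medium secures, while the MOM group on O5 ensures that even a transient ring opening could not reclose to the 8-farnesyl isomer.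

Step 10
Reactants: 15 (2S)-6-[(2E,6E)-farnesyl]-5,7-bis(methoxymethoxy)-2-[3,5-bis(methoxymethoxy)phenyl]chroman-4-one
Product: 16 (2S)-6-[(2E,6E)-farnesyl]-5,7-dihydroxy-2-(3,5-dihydroxyphenyl)chroman-4-one (target)
Conditions: HCl (1.25 M in MeOH), 40 °C
Reagents that add atoms: none
Why: Acid-catalysed acetal exchange with methanol removes all four aryl MOM ethers much faster than a trisubstituted alkene is protonated (the conditions in use for geranylated flavanones), and C2 should hold because ring B has no 2'- or 4'-hydroxyl that could open ring C through a quinone methide.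

Compound list
1 | resorcinol (benzene-1,3-diol) | Oc1cccc(O)c1 | starting material
2 | 1,3-bis(methoxymethoxy)benzene | COCOc1cccc(OCOC)c1 | intermediate
3 | (2E,6E)-farnesyl bromide | CC(C)=CCC/C(C)=C/CC/C(C)=C/CBr | starting material
4 | 2,6-bis(methoxymethoxy)phenyllithium | [Li]c1c(OCOC)cccc1OCOC | intermediate
5 | 2-[(2E,6E)-farnesyl]-1,3-bis(methoxymethoxy)benzene | CC(C)=CCC/C(C)=C/CC/C(C)=C/Cc1c(OCOC)cccc1OCOC | intermediate
6 | 2-{4-[(2E,6E)-farnesyl]-3,5-bis(methoxymethoxy)phenyl}-4,4,5,5-tetramethyl-1,3,2-dioxaborolane | CC(C)=CCC/C(C)=C/CC/C(C)=C/Cc1c(OCOC)cc(B2OC(C)(C)C(C)(C)O2)cc1OCOC | intermediate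
7 | 4-[(2E,6E)-farnesyl]-3,5-bis(methoxymethoxy)phenol | CC(C)=CCC/C(C)=C/CC/C(C)=C/Cc1c(OCOC)cc(O)cc1OCOC | intermediate
8 | 3-[(2E,6E)-farnesyl]-6-hydroxy-2,4-bis(methoxymethoxy)benzyl alcohol | CC(C)=CCC/C(C)=C/CC/C(C)=C/Cc1c(OCOC)cc(O)c(CO)c1OCOC | intermediate
9 | 3-[(2E,6E)-farnesyl]-6-hydroxy-2,4-bis(methoxymethoxy)benzaldehyde | CC(C)=CCC/C(C)=C/CC/C(C)=C/Cc1c(OCOC)cc(O)c(C=O)c1OCOC | intermediate
10 | racemic 1-{3-[(2E,6E)-farnesyl]-6-hydroxy-2,4-bis(methoxymethoxy)phenyl}prop-2-yn-1-ol | CC(C)=CCC/C(C)=C/CC/C(C)=C/Cc1c(OCOC)cc(O)c(C(O)C#C)c1OCOC | intermediate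
11 | 1-{3-[(2E,6E)-farnesyl]-6-hydroxy-2,4-bis(methoxymethoxy)phenyl}prop-2-yn-1-one | CC(C)=CCC/C(C)=C/CC/C(C)=C/Cc1c(OCOC)cc(O)c(C(=O)C#C)c1OCOC | intermediate
12 | 6-[(2E,6E)-farnesyl]-5,7-bis(methoxymethoxy)-4H-chromen-4-one | CC(C)=CCC/C(C)=C/CC/C(C)=C/Cc1c(OCOC)cc2c(c1OCOC)C(=O)C=CO2 | intermediate
13 | 2-[3,5-bis(methoxymethoxy)phenyl]-4,4,5,5-tetramethyl-1,3,2-dioxaborolane | COCOc1cc(OCOC)cc(B2OC(C)(C)C(C)(C)O2)c1 | intermediate
14 | [3,5-bis(methoxymethoxy)phenyl]boronic acid | COCOc1cc(OCOC)cc(B(O)O)c1 | intermediate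
15 | (2S)-6-[(2E,6E)-farnesyl]-5,7-bis(methoxymethoxy)-2-[3,5-bis(methoxymethoxy)phenyl]chroman-4-one | CC(C)=CCC/C(C)=C/CC/C(C)=C/Cc1c(OCOC)cc2c(c1OCOC)C(=O)C[C@@H](c1cc(OCOC)cc(OCOC)c1)O2 | intermediate
16 | (2S)-6-[(2E,6E)-farnesyl]-5,7-dihydroxy-2-(3,5-dihydroxyphenyl)chroman-4-one (CNP0186816.1) | CC(C)=CCC/C(C)=C/CC/C(C)=C/Cc1c(O)cc2c(c1O)C(=O)C[C@@H](c1cc(O)cc(O)c1)O2 | target

Total step count: 10. Longest linear sequence: 8 (steps 1–6, 9, 10).

Steps most likely to fail

Step 9. The electron-rich chromone with its peri 5-OMOM group may insert slowly, so that protodeboronation of 14 outruns the addition. Long contact with the basic aqueous phase may also erode the configuration by reversible ring opening. The fallback sets out from 9 and returns at 15, and takes the stereocentre from a resolution instead of an addition.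
- Methylmagnesium bromide adds to 9 to give the racemic 1-arylethanol F1, and manganese dioxide gives the acetophenone F2.
- Claisen–Schmidt condensation (KOH, EtOH) with 3,5-bis(methoxymethoxy)benzaldehyde F3, made from commercial 3,5-dihydroxybenzaldehyde and MOMCl, gives the (E)-chalcone F4.
- O1–H is the only free hydroxyl in that chalcone, so closure (NaOAc, EtOH, reflux) can give only the racemic 6-farnesyl flavanone F5.
- Kinetic resolution by Noyori–Ikariya transfer hydrogenation [RuCl(p-cymene)((R,R)-TsDPEN), HCO2H/Et3N] should reduce the (2R) enantiomer to the cis-(2R,4R)-flavan-4-ol F6 and leave 15, which is separated by chromatography.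

Step 3. The pinacolborane formed during the borylation may hydroborate or isomerise the farnesyl alkenes under iridium catalysis, or the borylation may stall on the bulky substrate. The fallback sets out from 13 (made in step 7 from the alkene-free ether) together with 3, and returns at 7, so the C–H borylation comes before the alkenes are present.
- Perborate oxidation of 13 gives 3,5-bis(methoxymethoxy)phenol F7, and TIPSCl/imidazole gives the triisopropylsilyl ether F8.
- n-BuLi should lithiate only between the two MOM ethers, because the bulky, non-coordinating silyl ether shields its own neighbours. Alkylation with 3 then gives the farnesylated silyl ether F9.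
- TBAF releases 7.

Step 6. Oxidation of the free para-alkylphenol (quinone methide formation, oligomerisation) may compete with oxidation of the hindered carbinol, and the very electron-rich benzylic alcohol may ionise on the oxidant surface. The fallback sets out from 9 and returns at 12, and masks O1 during the oxidation.
- Allyl bromide/K2CO3/DMF gives the O-allyl aldehyde F10, ethynylmagnesium bromide gives the O-allyl propargylic alcohol F11, and Dess–Martin periodinane gives the O-allyl ynone F12.
- Pd(PPh3)4/K2CO3/MeOH removes the aryl allyl ether under non-acidic conditions, and the released phenoxide closes 6-endo onto the alkynone in the same flask to give 12.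

Further compounds
F1 | step 9 | racemic 1-{3-[(2E,6E)-farnesyl]-6-hydroxy-2,4-bis(methoxymethoxy)phenyl}ethanol | CC(C)=CCC/C(C)=C/CC/C(C)=C/Cc1c(OCOC)cc(O)c(C(C)O)c1OCOC
F2 | step 9 | 1-{3-[(2E,6E)-farnesyl]-6-hydroxy-2,4-bis(methoxymethoxy)phenyl}ethanone | CC(C)=CCC/C(C)=C/CC/C(C)=C/Cc1c(OCOC)cc(O)c(C(C)=O)c1OCOC
F3 | step 9 | 3,5-bis(methoxymethoxy)benzaldehyde | COCOc1cc(C=O)cc(OCOC)c1
F4 | step 9 | (E)-1-{3-[(2E,6E)-farnesyl]-6-hydroxy-2,4-bis(methoxymethoxy)phenyl}-3-[3,5-bis(methoxymethoxy)phenyl]prop-2-en-1-one | CC(C)=CCC/C(C)=C/CC/C(C)=C/Cc1c(OCOC)cc(O)c(C(=O)/C=C/c2cc(OCOC)cc(OCOC)c2)c1OCOC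
F5 | step 9 | racemic 6-[(2E,6E)-farnesyl]-5,7-bis(methoxymethoxy)-2-[3,5-bis(methoxymethoxy)phenyl]chroman-4-one | CC(C)=CCC/C(C)=C/CC/C(C)=C/Cc1c(OCOC)cc2c(c1OCOC)C(=O)CC(c1cc(OCOC)cc(OCOC)c1)O2
F6 | step 9 | (2R,4R)-6-[(2E,6E)-farnesyl]-5,7-bis(methoxymethoxy)-2-[3,5-bis(methoxymethoxy)phenyl]chroman-4-ol | CC(C)=CCC/C(C)=C/CC/C(C)=C/Cc1c(OCOC)cc2c(c1OCOC)[C@H](O)C[C@H](c1cc(OCOC)cc(OCOC)c1)O2
F7 | step 3 | 3,5-bis(methoxymethoxy)phenol | COCOc1cc(O)cc(OCOC)c1
F8 | step 3 | [3,5-bis(methoxymethoxy)phenoxy]triisopropylsilane | COCOc1cc(O[Si](C(C)C)(C(C)C)C(C)C)cc(OCOC)c1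
F9 | step 3 | {4-[(2E,6E)-farnesyl]-3,5-bis(methoxymethoxy)phenoxy}triisopropylsilane | CC(C)=CCC/C(C)=C/CC/C(C)=C/Cc1c(OCOC)cc(O[Si](C(C)C)(C(C)C)C(C)C)cc1OCOC
F10 | step 6 | 6-allyloxy-3-[(2E,6E)-farnesyl]-2,4-bis(methoxymethoxy)benzaldehyde | CC(C)=CCC/C(C)=C/CC/C(C)=C/Cc1c(OCOC)cc(OCC=C)c(C=O)c1OCOC
F11 | step 6 | racemic 1-{6-allyloxy-3-[(2E,6E)-farnesyl]-2,4-bis(methoxymethoxy)phenyl}prop-2-yn-1-ol | CC(C)=CCC/C(C)=C/CC/C(C)=C/Cc1c(OCOC)cc(OCC=C)c(C(O)C#C)c1OCOC
F12 | step 6 | 1-{6-allyloxy-3-[(2E,6E)-farnesyl]-2,4-bis(methoxymethoxy)phenyl}prop-2-yn-1-one | CC(C)=CCC/C(C)=C/CC/C(C)=C/Cc1c(OCOC)cc(OCC=C)c(C(=O)C#C)c1OCOC
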